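The lactone carbons C2–C5 of the butyrolactone ring are read as a succinic acid chain whose adjacent carbons C3 and C4 each carry one benzylic carbon. The target is therefore traced back to a twisted (E,E)-bis(arylidene)succinic half-ester, assembled by two Stobbe condensations, with the free acid on the syringylidene carbon (future C3) and the methyl ester on the trimethoxybenzylidene carbon (future C4). One carboxylate-directed asymmetric hydrogenation with a cationic monovalent rhodium bisphosphine catalyst reduces only the trimethoxybenzylidene alkene and sets C4 as (R). Ester reduction, lactonisation and MOM removal then close the ring and finish the synthesis.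

Key step: step 5

Remark on numbering: lactone atoms are O1, C2 (carbonyl), C3 (arylidene-bearing), C4 (stereocentre with the trimethoxybenzyl group), C5 (OCH2); the target is (4R) with an (E) exocyclic alkene.
Remark on the ligand: (S,S)-Et-DuPhos is specified by analogy with the quadrant model for arylidenesuccinic half-esters; it is assumed that the same sense holds for the diene substrate, and the mirror-image ligand would be substituted unchanged should the first run show the opposite sense.
Remark on handling: compound 7 is a fulgenic-acid-type diene and is kept under amber light to prevent electrocyclisation and E/Z isomerisation.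

Step 1
Reactants: 1 syringaldehyde
Product: 2 4-(methoxymethoxy)-3,5-dimethoxybenzaldehyde
Conditions: MOMCl, iPr2NEt, CH2Cl2, 0 °C to rt
Reagents that add atoms: chloromethyl methyl ether (MOMCl), COCCl
Why: Base-mediated O-alkylation of the phenol (MOM ether formation) masks the phenoxide that would otherwise deactivate the aldehyde in the Stobbe condensations, and the acetal survives every basic, reductive and hydrogenation step before the final acid treatment.

Step 2
Reactants: 2 4-(methoxymethoxy)-3,5-dimethoxybenzaldehyde; 3 dimethyl succinate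
Product: 4 (E)-3-(methoxycarbonyl)-4-[4-(methoxymethoxy)-3,5-dimethoxyphenyl]but-3-enoic acid
Conditions: NaOMe, MeOH, reflux; then cold 1 M HCl to pH 3
Reagents that add atoms: none
Why: Stobbe condensation, in which aldol addition of the succinate enolate, lactonisation onto the distal ester and E1cB ring-opening give the (E)-arylidene half-ester with the ester on the alkene carbon and the carboxylate on CH2, carboxylate formation driving the reaction.

Step 3
Reactants: 4 (E)-3-(methoxycarbonyl)-4-[4-(methoxymethoxy)-3,5-dimethoxyphenyl]but-3-enoic acid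
Product: 5 dimethyl (E)-2-[4-(methoxymethoxy)-3,5-dimethoxybenzylidene]succinate
Conditions: MeI, K2CO3, DMF, rt
Reagents that add atoms: iodomethane, CI
Why: SN2 O-methylation of the potassium carboxylate under non-acidic conditions keeps the MOM acetal and the (E)-alkene intact and restores the diester needed for a second enolisation.

Step 4
Reactants: 5 dimethyl (E)-2-[4-(methoxymethoxy)-3,5-dimethoxybenzylidene]succinate; 6 3,4,5-trimethoxybenzaldehyde
Product: 7 (2E,3E)-2-[4-(methoxymethoxy)-3,5-dimethoxybenzylidene]-3-(3,4,5-trimethoxybenzylidene)succinic acid 4-methyl ester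
Conditions: NaOMe, MeOH, reflux, amber glassware; then cold 1 M HCl to pH 3
Reagents that add atoms: none
Why: Second Stobbe condensation, in which the only enolisable CH2 of 5 adds to aldehyde 6 and the alkoxide lactonises onto the ester on the syringylidene carbon, so that E1cB opening leaves the free acid on that carbon and the methyl ester on the new trimethoxybenzylidene carbon, the hindered diene settling in the thermodynamically preferred (E,E) geometry.

Step 5
Reactants: 7 (2E,3E)-2-[4-(methoxymethoxy)-3,5-dimethoxybenzylidene]-3-(3,4,5-trimethoxybenzylidene)succinic acid 4-methyl ester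
Product: 8 (2E,3R)-2-[4-(methoxymethoxy)-3,5-dimethoxybenzylidene]-3-(3,4,5-trimethoxybenzyl)succinic acid 4-methyl ester
Conditions: [Rh(cod)((S,S)-Et-DuPhos)]BF4 (2 mol%), NaOMe (10 mol%), H2 (4 bar), degassed MeOH, 25 °C, dark; stopped after one equivalent of H2
Reagents that add atoms: none
Why: Proposed new method: the carboxylate of 7 binds cationic monovalent rhodium and, together with the trimethoxybenzylidene C=C one carbon away, forms the five-membered chelate typical of itaconate half-esters, after which oxidative addition of H2, migratory insertion and reductive elimination add both hydrogens syn to one alkene face. The closest known reaction type is the rhodium–bisphosphine asymmetric hydrogenation of Stobbe arylidenesuccinic half-esters, the new element being discrimination between two arylidenes in one molecule. No ring is closed and no skeletal bond is formed. The new C4 stereocentre (R) is controlled by the chiral bisphosphine, whose quadrant blocking selects the alkene face within the chelate. The step needs chemoselectivity for one alkene: the syringylidene C=C carries the carboxylate directly, so chelation there would require a strained four-membered ring, and its only itaconate-type donor is an ester carbonyl, a substrate class that reacts much more slowly with such catalysts, while the twist of the diene keeps the two alkenes from behaving as one conjugated unit. Limiting hydrogen uptake to one equivalent guards against over-reduction.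

Step 6
Reactants: 8 (2E,3R)-2-[4-(methoxymethoxy)-3,5-dimethoxybenzylidene]-3-(3,4,5-trimethoxybenzyl)succinic acid 4-methyl ester
Product: 10 (R,E)-3-[4-(methoxymethoxy)-3,5-dimethoxybenzylidene]-4-(3,4,5-trimethoxybenzyl)dihydrofuran-2(3H)-one, via hydroxy acid 9 (not isolated)
Conditions: KHCO3 (1.0 equiv), EtOH/H2O; Ca(BH4)2 (from CaCl2 and NaBH4), EtOH, −10 to 0 °C; then 1 M HCl, 0 °C to rt
Reagents that add atoms: none
Why: Ca(BH4)2 reduces a carboxylic ester but neither a carboxylate salt nor the electron-rich carboxylate-bearing arylidene (the known chemoselective borohydride reduction of succinic half-ester salts), and acidification lets the new primary alcohol close the five-membered lactone onto the conjugated acid by 5-exo-trig acyl substitution, C4 being shielded from epimerisation by the weak base and low temperature.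

Step 7
Reactants: 10 (R,E)-3-[4-(methoxymethoxy)-3,5-dimethoxybenzylidene]-4-(3,4,5-trimethoxybenzyl)dihydrofuran-2(3H)-one
Product: 11 (R,E)-3-(4-hydroxy-3,5-dimethoxybenzylidene)-4-(3,4,5-trimethoxybenzyl)dihydrofuran-2(3H)-one
Conditions: conc. HCl (cat.), MeOH, 45 °C
Reagents that add atoms: none
Why: Acid-catalysed acetal exchange (MOM deprotection) transfers the methylene unit to methanol as dimethoxymethane, so no free formaldehyde can attack the electron-rich rings, while the lactone, the (E)-arylidene and the C4 centre, which is not alpha to the carbonyl, should be untouched.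

Compound list
1 | syringaldehyde (4-hydroxy-3,5-dimethoxybenzaldehyde) | COc1cc(C=O)cc(OC)c1O | starting material
2 | 4-(methoxymethoxy)-3,5-dimethoxybenzaldehyde | COCOc1c(OC)cc(C=O)cc1OC | intermediate
3 | dimethyl succinate | COC(=O)CCC(=O)OC | starting material
4 | (E)-3-(methoxycarbonyl)-4-[4-(methoxymethoxy)-3,5-dimethoxyphenyl]but-3-enoic acid | COC(=O)/C(=C/c1cc(OC)c(OCOC)c(OC)c1)CC(=O)O | intermediate
5 | dimethyl (E)-2-[4-(methoxymethoxy)-3,5-dimethoxybenzylidene]succinate | COC(=O)/C(=C/c1cc(OC)c(OCOC)c(OC)c1)CC(=O)OC | intermediate
6 | 3,4,5-trimethoxybenzaldehyde | COc1cc(C=O)cc(OC)c1OC | starting material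
7 | (2E,3E)-2-[4-(methoxymethoxy)-3,5-dimethoxybenzylidene]-3-(3,4,5-trimethoxybenzylidene)succinic acid 4-methyl ester | COC(=O)/C(=C/c1cc(OC)c(OC)c(OC)c1)C(=C/c1cc(OC)c(OCOC)c(OC)c1)\C(=O)O | intermediate
8 | (2E,3R)-2-[4-(methoxymethoxy)-3,5-dimethoxybenzylidene]-3-(3,4,5-trimethoxybenzyl)succinic acid 4-methyl ester | COC(=O)[C@H](Cc1cc(OC)c(OC)c(OC)c1)C(=C/c1cc(OC)c(OCOC)c(OC)c1)\C(=O)O | intermediate
9 | (2E,3R)-4-hydroxy-2-[4-(methoxymethoxy)-3,5-dimethoxybenzylidene]-3-(3,4,5-trimethoxybenzyl)butanoic acid (present as its carboxylate, not isolated) | OC[C@H](Cc1cc(OC)c(OC)c(OC)c1)C(=C/c1cc(OC)c(OCOC)c(OC)c1)\C(=O)O | intermediate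
10 | (R,E)-3-[4-(methoxymethoxy)-3,5-dimethoxybenzylidene]-4-(3,4,5-trimethoxybenzyl)dihydrofuran-2(3H)-one | COCOc1c(OC)cc(/C=C2/C(=O)OC[C@@H]2Cc2cc(OC)c(OC)c(OC)c2)cc1OC | intermediate
11 | (R,E)-3-(4-hydroxy-3,5-dimethoxybenzylidene)-4-(3,4,5-trimethoxybenzyl)dihydrofuran-2(3H)-one (CNP0198204.1) | COc1cc(/C=C2/C(=O)OC[C@@H]2Cc2cc(OC)c(OC)c(OC)c2)cc(OC)c1O | target

Total step count: 7
Longest linear sequence: 7 steps (1 to 11)

Steps most likely to fail

Step 5. The hydrogenation may lose chemoselectivity (reduction of the syringylidene alkene or of both alkenes) or show poor facial selectivity at C4. The fallback sets out from 6 and 3, uses 2, and returns at 10. It introduces the stereocentre before the second arylidene exists. Stobbe condensation of 6 with 3 (NaOMe, MeOH, reflux) gives (E)-3-(methoxycarbonyl)-4-(3,4,5-trimethoxyphenyl)but-3-enoic acid F1. Asymmetric hydrogenation of this simple arylidenesuccinic half-ester with the same rhodium bisphosphine catalyst is established chemistry and gives (R)-3-(methoxycarbonyl)-4-(3,4,5-trimethoxyphenyl)butanoic acid F2. Ca(BH4)2 reduction of its potassium salt followed by acid gives (R)-4-(3,4,5-trimethoxybenzyl)dihydrofuran-2(3H)-one F3. Its lithium enolate (LiN(SiMe3)2, THF, −78 °C) adds to aldehyde 2 to give the aldol (4R)-3-{hydroxy[4-(methoxymethoxy)-3,5-dimethoxyphenyl]methyl}-4-(3,4,5-trimethoxybenzyl)dihydrofuran-2(3H)-one F4 as a diastereomer mixture. MsCl/Et3N converts it into the mesylate F5, and DBU eliminates to the thermodynamically favoured (E)-arylidene lactone 10.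

Step 4. The second condensation may suffer from base-induced migration of the arylidene double bond of 5, slow reaction of the hindered enolate, or geometric scrambling under prolonged heating. The fallback sets out from 5 and 6 and returns at 7. It splits the condensation into a kinetic aldol and a separate ring-opening. Diester 5 is deprotonated with LiN(iPr)2 in THF at −78 °C and aldehyde 6 is added. Warming lets the aldolate lactonise to methyl (E)-4-[4-(methoxymethoxy)-3,5-dimethoxybenzylidene]-5-oxo-2-(3,4,5-trimethoxyphenyl)tetrahydrofuran-3-carboxylate F6, which is isolated. Brief treatment with DBU in THF then opens the lactone by E1cB elimination to 7, with the same placement of acid and ester.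

Step 6. The reduction may be accompanied by epimerisation at C4 through the allylic ester enolate in the basic medium, or by incomplete discrimination between ester and carboxylate. The fallback sets out from 8 and returns at 10. It avoids basic conditions by reducing both carbonyls and re-oxidising one. The acid of 8 is esterified under neutral conditions (Me3SiCHN2, MeOH/toluene, 0 °C) to dimethyl (2E,3R)-2-[4-(methoxymethoxy)-3,5-dimethoxybenzylidene]-3-(3,4,5-trimethoxybenzyl)succinate F7. iBu2AlH (CH2Cl2, −78 °C) reduces both esters to (2E,3R)-2-[4-(methoxymethoxy)-3,5-dimethoxybenzylidene]-3-(3,4,5-trimethoxybenzyl)butane-1,4-diol F8. MnO2 (CH2Cl2, rt) oxidises only the allylic alcohol, the resulting enal closes to the lactol (4R,E)-3-[4-(methoxymethoxy)-3,5-dimethoxybenzylidene]-4-(3,4,5-trimethoxybenzyl)tetrahydrofuran-2-ol F9, and further oxidation by MnO2 gives 10 with the carbonyl on the arylidene-bearing carbon.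

Further compounds
F1 | step 5 | (E)-3-(methoxycarbonyl)-4-(3,4,5-trimethoxyphenyl)but-3-enoic acid | COC(=O)/C(=C/c1cc(OC)c(OC)c(OC)c1)CC(=O)O
F2 | step 5 | (R)-3-(methoxycarbonyl)-4-(3,4,5-trimethoxyphenyl)butanoic acid | COC(=O)[C@H](Cc1cc(OC)c(OC)c(OC)c1)CC(=O)O
F3 | step 5 | (R)-4-(3,4,5-trimethoxybenzyl)dihydrofuran-2(3H)-one | O=C1OC[C@@H](C1)Cc2cc(OC)c(OC)c(OC)c2
F4 | step 5 | (4R)-3-{hydroxy[4-(methoxymethoxy)-3,5-dimethoxyphenyl]methyl}-4-(3,4,5-trimethoxybenzyl)dihydrofuran-2(3H)-one (diastereomer mixture at C3 and the carbinol carbon) | COCOc1c(OC)cc(C(O)C2C(=O)OC[C@@H]2Cc2cc(OC)c(OC)c(OC)c2)cc1OC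
F5 | step 5 | [4-(methoxymethoxy)-3,5-dimethoxyphenyl][(4R)-2-oxo-4-(3,4,5-trimethoxybenzyl)tetrahydrofuran-3-yl]methyl methanesulfonate (diastereomer mixture) | COCOc1c(OC)cc(C(OS(C)(=O)=O)C2C(=O)OC[C@@H]2Cc2cc(OC)c(OC)c(OC)c2)cc1OC
F6 | step 4 | methyl (E)-4-[4-(methoxymethoxy)-3,5-dimethoxybenzylidene]-5-oxo-2-(3,4,5-trimethoxyphenyl)tetrahydrofuran-3-carboxylate (cis/trans mixture) | COC(=O)C1C(c2cc(OC)c(OC)c(OC)c2)OC(=O)/C1=C/c1cc(OC)c(OCOC)c(OC)c1
F7 | step 6 | dimethyl (2E,3R)-2-[4-(methoxymethoxy)-3,5-dimethoxybenzylidene]-3-(3,4,5-trimethoxybenzyl)succinate | COC(=O)[C@H](Cc1cc(OC)c(OC)c(OC)c1)C(=C/c1cc(OC)c(OCOC)c(OC)c1)\C(=O)OC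
F8 | step 6 | (2E,3R)-2-[4-(methoxymethoxy)-3,5-dimethoxybenzylidene]-3-(3,4,5-trimethoxybenzyl)butane-1,4-diol | OC[C@H](Cc1cc(OC)c(OC)c(OC)c1)C(=C/c1cc(OC)c(OCOC)c(OC)c1)\CO
F9 | step 6 | (4R,E)-3-[4-(methoxymethoxy)-3,5-dimethoxybenzylidene]-4-(3,4,5-trimethoxybenzyl)tetrahydrofuran-2-ol (anomer mixture) | COCOc1c(OC)cc(/C=C2/C(O)OC[C@@H]2Cc2cc(OC)c(OC)c(OC)c2)cc1OC
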